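The data are calculated for substances that don't exist, noise included.

**Time and temperature.** Time does little to the green run at −10 °C, whose Jb reads 26 % at 48.0 h and 26 % at 120 h, but the red flask at 5 °C has sunk to 16 % by 60.0 h, so the question is whether its Jb is heading for nothing.

all flasks: Ja 2.1 M; Jd 250 mM
- red: Jf 0.63 M; temperature 5 °C; the very flask that is asked about, followed so far
- green: Jf 0.63 M; temperature −10 °C; run made earlier
- flask: Jf 0.630 M; temperature 5 °C; time 4.0 d

| run | time / h | Jb / % |
|---|---|---|
| red | 3.00 | 34 |
| red | 8.00 | 27 |
| red | 15.0 | 27 |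
| red | 25.0 | 24 |
| red | 40.0 | 25 |
| red | 50.0 | 22 |
| red | 60.0 | 16 |
| green | 6.00 | 18 |
| green | 15.0 | 21 |
| green | 30.0 | 25 |
| green | 48.0 | 26 |
| green | 96.0 | 26 |
| green | 120 | 26 |

(each reading ± 1.5 percentage points)

- maple: at 4.0 d add Jd, 50.0 % of the amount charged, then wait 4.0 d
- elm: at 4.0 d take out 90 % of the Jb then present, then wait 4.0 d
- oak: at 4.0 d raise the temperature by 20 K, then wait 4.0 d
- larch: change nothing and wait 4.0 d more

- Jb that was removed still counts
- on the list of suspects stand: Jb <-> Je; Ja <-> Jb; Ja + Jf -> Jg; Jb + Jd <-> Jc + Jd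
- additions bring no volume worth counting

- Jb, in percent of the Ja first charged, at 4.0 d
- the remedy with the largest gain of Jb, or "none" below 2 percentage points (maple / elm / oak / larch / none)
- Jb present, with what was taken out counted in, in percent of the Ja first charged, after maple
- Jb present, with what was taken out counted in, in percent of the Ja first charged, after oak

**The opposite outcome.** For Jb to vanish, material must leave for good, and among the suspects Ja + Jf -> Jg is the step drawn one way. It spends Ja and Jf one for one, so an emptied flask asks for a Jf charge equal to the Ja charge. In the red flask Jf is the limiting reagent, its charge being 0.300 of the Ja charge, which stands 0.523 decades, in decimal logarithms, short of parity. That leaves 0.700 of the Ja charge beyond the reach of Jf, and this number, one minus the charge ratio, is the free fraction.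

**The reckoning.** The logarithm of Jb is the logarithm of the free fraction, −0.155, plus that of Jb's share of it. The last two red readings average 19.0 %, a share of 0.271, while the green run reads a share of 0.371. One decade lower asks for a share of 0.0271, which neither run shows. The reckoning here therefore commits to about 19.0 % at 4.0 d, or a little less. Maple and oak take nothing from the free fraction, so this reckoning keeps both near that figure. In this reckoning elm banks 17.1 %, and the same share of the remainder brings the total to 31.5 %, a gain of 12 percentage points.

**Forecast and result.** The forecast, on the ground that “The late decay is about 0.03 per hour”, gave 8 % (range 3 % to 14 %), elm as the best remedy, 5 % after maple and 5 % after oak, well below the reckoning here. The flask gives 17.4 %, with elm best at a gain of 9.8 points, 15.4 % after maple and 20.8 % after oak.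

    Jb ⇌ Je (K = 2.40, k = 0.0230 h⁻¹, Ea = 103 kJ mol⁻¹, ΔH = −30.0 kJ mol⁻¹)
    Ja ⇌ Jb (K = 1.70, k = 0.590 h⁻¹, Ea = 97.0 kJ mol⁻¹, ΔH = −20.0 kJ mol⁻¹)
    Ja + Jf → Jg (k = 0.540 L mol⁻¹ h⁻¹, Ea = 77.0 kJ mol⁻¹)
    Jb + Jd ⇌ Jc + Jd, rate k4*[Jd]*[Jb] forward; the back reaction follows from the equilibrium constant (K = 0.680, k = 1.70 L mol⁻¹ h⁻¹, Ea = 47.0 kJ mol⁻¹, ΔH = −27.0 kJ mol⁻¹)
    (constants at 5 °C)

**Neighbour flask.** The asked flask's Jb at 4.0 d is a share of 0.248 of its free fraction. The neighbour flask, charged with 1.6 M of Jf, stands 0.118 decades short of parity, so its free fraction is 0.238, and the same share gives 5.90 %. At 96.0 h the neighbour flask holds 76.0 % of Jg, keeps 0.26 % of its Jf, and shows Jb at 5.59 %.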